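Readings and results are calculated with made-up constants; scatter was added.

I watched the partner.

| flask | starting material | partner | second substrate | remark | time |
|---|---|---|---|---|---|
| Thursday's | 0.25 M | 1.2 equiv | 1 equiv | run made earlier |  |
| Tuesday's | 0.12 M | 1.2 equiv | 1 equiv | run made earlier |  |
| dawn | 0.25 M | 1.20 equiv | 1.00 equiv | everything together in a closed stirred flask, run for 6.0 h | 6.0 h |
| midnight | 0.25 M | 1.20 equiv | 1.00 equiv | plug flow through a tube for 6.0 h, no back-mixing | 6.0 h |
| dusk | 0.25 M | 1.20 equiv | 1.00 equiv | a single well-mixed tank run continuously and read at steady state, 6.0 h in it on average |  |
| spring | 0.25 M | 1.20 equiv | 1.00 equiv | one stirred flow tank at steady state, fed with the mixture as stated, mean residence time 60.0 h |  |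

- Thursday's (time / h: target / %, over-reaction product / %): 0.500: 21.6, 2.7; 0.833: 26.1, 4.5; 1.50: 29.2, 8.0; 3.00: 27.2, 13.9; 6.00: 21.2, 19.8
- Tuesday's (time / min: target / %, over-reaction product / %): 15.0: 7.7, 0; 30.0: 13.6, 1.0; 40.0: 16.0, 1.1; 60.0: 19.3, 2.2; 80.0: 21.8, 3.7

(standard deviation of a reading: 0.3 percentage points)

- the set-up with the highest share of target in all that became target or over-reaction product, at the outlet or at the end ("none" if the first two lie within 2 percentage points) (dawn / midnight / dusk / spring / none)
- share of target in all that became target or over-reaction product, at the outlet or at the end, dawn
- share of target in all that became target or over-reaction product, at the outlet or at the end, midnight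
- share of target in all that became target or over-reaction product, at the outlet or at the end, dusk
- share of target in all that became target or over-reaction product, at the outlet or at the end, spring

- the stated concentrations are those of everything mixed, before any reaction; amounts are the same in each set-up
- the earlier runs were made in a closed, stirred flask

In the first instants target rose fast: after 0.500 h Thursday's run read 21.6%, against 13.6% for Tuesday's dilute run at the same time. A first-order step gives equal percentages at equal times, so I took target formation to need a partner molecule. In the middle of Thursday's run target peaked, as a reading, near 29.2% at 1.50 h, while over-reaction product kept climbing. By 6.00 h the two stood at 21.2% and 19.8%, a share of 51.7%. I expected that share for dawn and for midnight, since a tube without back-mixing repeats the closed flask's history.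

So I read one quantity from Thursday's run: over-reaction product formed per hour per unit of target, a pseudo-first-order constant. It read 0.190 h⁻¹ early, 0.139 h⁻¹ in the middle and 0.0813 h⁻¹ late, each reading lower than the one before, and I took this fall to follow the partner concentration.

In a steady tank over-reaction product leaves as fast as it forms. Its amount over target is therefore this constant times the mean residence time, and the share is one over one plus that product. The middle reading gave dusk 54.4%, more than the share of Thursday's run by 2.7 percentage points, so I chose dusk. The late reading gave spring 17.0%, and I expected more, the constant still falling.

The forecast gave 51.7%, 51.7%, 52.7% and 21% in the order asked, and best none: “The top two lie within 2 points, so none.”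

The set-ups gave 51.7%, 51.7%, 56.8% and 34.3%, so dusk stood highest, and spring lay 13 points above the forecast.

    starting material + partner ⇌ target (K = 9.60 M⁻¹, k = 0.0470 M⁻¹ min⁻¹)
    second substrate + partner ⇌ second product (K = 4.90 M⁻¹, k = 0.0530 M⁻¹ min⁻¹)
    partner → decomposed reagent (k = 0.00260 min⁻¹)
    partner + target → over-reaction product (k = 0.0330 M⁻¹ min⁻¹)

With partner as charged, at 0.300 M, target's half-life by over-reaction was 1.2 h, short against the 6.0 h spent on average in dusk's tank. Dusk's share gives the constant as 0.127 h⁻¹ against my middle reading of 0.139 h⁻¹, which puts partner at 0.0641 M, while spring's gives 0.0319 h⁻¹, 2.55 times below my late reading of 0.0813 h⁻¹, with partner at 0.0161 M.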